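**Retrosynthetic overview**
- The target is an achiral pentamer A–O–B–O–C–O–D–O–E (A = 2,4,6-trihydroxyphenyl end, E = 3,4,5-trihydroxyphenyl end). It has no C–C bond outside its five benzene rings, so the strategic bonds are the four aryl–O bonds, and the last step is a 13-fold O-demethylation.
- B–O–C, C–O–D and D–O–E are each cut into a hindered phenoxide and an aryl(2,4,6-trimethoxyphenyl)iodonium salt. The salt acts as a polarity-inverted aryl cation equivalent of an electron-rich ring, so a normally nucleophilic arene carbon is joined to a phenoxide oxygen without metal.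
- One salt, (3,4,5-trimethoxyphenyl)(TMP)iodonium tosylate, is used twice: as ring E and, after regioselective loss of its central methyl, as ring C. Ring D (key step) is delivered from an ortho-pivaloyloxy iodonium salt whose ester is the masked phenol for the E-arylation.
- A–O–B is made first by SNAr on 2-fluoro-4,6-dimethoxybenzaldehyde; a Dakin oxidation then turns CHO into the B-ring phenol.
- No ring is constructed: all five rings are bought as methyl ethers and joined in the order A–B, then C, D, E, the growing chain always being the phenol.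

Assumption: the target has no stereocentre (achiral), so no stereocontrol is needed; the five methoxylated monomers used as starting materials are taken as catalogue compounds.

**Route**

Step 1
Reactants: 1 2,4,6-trimethoxyphenol; 2 2-fluoro-4,6-dimethoxybenzaldehyde
Product: 3 2,4-dimethoxy-6-(2,4,6-trimethoxyphenoxy)benzaldehyde
Conditions: K2CO3, DMSO, 120 °C, N2
Reagents that add atoms: none
Why: SNAr, in which the ortho-formyl group stabilises the Meisenheimer adduct, fluoride is the leaving group and both methoxy groups sit meta to the reacting carbon, so the hindered phenoxide of 1 displaces fluoride.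

Step 2
Reactants: 3 2,4-dimethoxy-6-(2,4,6-trimethoxyphenoxy)benzaldehyde
Product: 5 2,4-dimethoxy-6-(2,4,6-trimethoxyphenoxy)phenol, via aryl formate 4 (not isolated)
Conditions: 30% H2O2, cat. H2SO4, MeOH, rt
Reagents that add atoms: hydrogen peroxide, OO
Why: Dakin-type (acid-catalysed Baeyer–Villiger) oxidation in which the 2,4,6-trioxygenated aryl group migrates to oxygen and formate 4 is methanolysed in situ, the same way 2,4,6-trimethoxyphenol is made from its aldehyde.

Step 3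
Reactants: 6 5-iodo-1,2,3-trimethoxybenzene; 7 1,3,5-trimethoxybenzene
Product: 9 (3,4,5-trimethoxyphenyl)(2,4,6-trimethoxyphenyl)iodonium tosylate, via hydroxy(tosyloxy)iodoarene 8 (not isolated)
Conditions: mCPBA, TsOH·H2O, MeCN, 55 °C; then 7, rt; Et2O trituration
Reagents that add atoms: p-toluenesulfonic acid monohydrate, Cc1ccc(cc1)S(O)(=O)=O.O
Why: One-pot oxidation of the aryl iodide to a Koser-type λ3-iodane followed by SEAr of 1,3,5-trimethoxybenzene at iodine(III) gives the unsymmetrical diaryliodonium tosylate, which precipitates from ether.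

Step 4
Reactants: 5 2,4-dimethoxy-6-(2,4,6-trimethoxyphenoxy)phenol; 9 (3,4,5-trimethoxyphenyl)(2,4,6-trimethoxyphenyl)iodonium tosylate
Product: 10 5-[2,4-dimethoxy-6-(2,4,6-trimethoxyphenoxy)phenoxy]-1,2,3-trimethoxybenzene
Conditions: Cs2CO3, MeCN, 65 °C
Reagents that add atoms: none
Why: Metal-free O-arylation with a diaryliodonium salt (ligand exchange at iodine, then ligand coupling), in which the 2,4,6-trimethoxyphenyl group is a non-transferred dummy, the di-ortho-substituted phenoxide is tolerated and C-arylation is excluded because both ortho positions and the para position are substituted.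

Step 5
Reactants: 10 5-[2,4-dimethoxy-6-(2,4,6-trimethoxyphenoxy)phenoxy]-1,2,3-trimethoxybenzene
Product: 12 4-[2,4-dimethoxy-6-(2,4,6-trimethoxyphenoxy)phenoxy]-2,6-dimethoxyphenol, via trimethylsilyl ether 11 (not isolated)
Conditions: TMSI (1.3 equiv), CH2Cl2, 0 °C → rt; then MeOH
Reagents that add atoms: none
Why: Regioselective O-demethylation, since the central methoxy of the 1,2,3-trimethoxy triad is the only one of the eight forced out of the ring plane (most Lewis-basic oxygen, strain relieved on cleavage), so TMSI silylates it and iodide removes its methyl first, as known for 3,4,5-trimethoxyphenyl rings of podophyllotoxin-type lignans.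

Step 6
Reactants: 13 2,3,4-trimethoxyphenol
Product: 14 6-iodo-2,3,4-trimethoxyphenol
Conditions: I2, NaHCO3, THF–H2O, 0 °C → rt
Reagents that add atoms: iodine, II
Why: Electrophilic aromatic iodination through the phenoxide, which directs to the only free ortho position (C6) because the para position carries OMe.

Step 7
Reactants: 14 6-iodo-2,3,4-trimethoxyphenol
Product: 15 6-iodo-2,3,4-trimethoxyphenyl pivalate
Conditions: PivCl, Et3N, cat. DMAP, CH2Cl2, 0 °C → rt
Reagents that add atoms: pivaloyl chloride, CC(C)(C)C(Cl)=O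
Why: DMAP-catalysed O-acylation masks the phenol as a hindered ester that withstands peracid, TsOH and phenoxides and makes the ring less electron-rich than the dummy ring of the later salt.

Step 8
Reactants: 15 6-iodo-2,3,4-trimethoxyphenyl pivalate; 7 1,3,5-trimethoxybenzene
Product: 17 [2-(pivaloyloxy)-3,4,5-trimethoxyphenyl](2,4,6-trimethoxyphenyl)iodonium tosylate, via hydroxy(tosyloxy)iodoarene 16 (not isolated)
Conditions: mCPBA, TsOH·H2O, MeCN, 55 °C; then 7, rt; Et2O trituration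
Reagents that add atoms: p-toluenesulfonic acid monohydrate, Cc1ccc(cc1)S(O)(=O)=O.O
Why: Same one-pot Koser-iodane formation and SEAr of 1,3,5-trimethoxybenzene as in step 3, done on the monomer so that no λ3-iodane is ever generated next to an aryloxy ring it could attack.

Step 9 (key step)
Reactants: 12 4-[2,4-dimethoxy-6-(2,4,6-trimethoxyphenoxy)phenoxy]-2,6-dimethoxyphenol; 17 [2-(pivaloyloxy)-3,4,5-trimethoxyphenyl](2,4,6-trimethoxyphenyl)iodonium tosylate
Product: 19 6-{4-[2,4-dimethoxy-6-(2,4,6-trimethoxyphenoxy)phenoxy]-2,6-dimethoxyphenoxy}-2,3,4-trimethoxyphenol, via tetramer pivalate 18 (not isolated)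
Conditions: Cs2CO3, MeCN, 65 °C; then MeOH, 60 °C
Reagents that add atoms: none
Why: Metal-free O-arylation in which salt 17 acts as the aryl cation (polarity-inverted) equivalent of the pentaoxygenated ring D, so the 2,6-dimethoxyphenoxide of 12 is joined to a normally nucleophilic arene carbon by ligand coupling at iodine (ortho-acyloxy aryl transferred, trimethoxyphenyl retained), and the pivalate is then removed by carbonate-catalysed methanolysis in the same pot.

Step 10
Reactants: 19 6-{4-[2,4-dimethoxy-6-(2,4,6-trimethoxyphenoxy)phenoxy]-2,6-dimethoxyphenoxy}-2,3,4-trimethoxyphenol; 9 (3,4,5-trimethoxyphenyl)(2,4,6-trimethoxyphenyl)iodonium tosylate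
Product: 20 5-(6-{4-[2,4-dimethoxy-6-(2,4,6-trimethoxyphenoxy)phenoxy]-2,6-dimethoxyphenoxy}-2,3,4-trimethoxyphenoxy)-1,2,3-trimethoxybenzene
Conditions: Cs2CO3, MeCN, 70 °C
Reagents that add atoms: none
Why: Second use of salt 9 in a metal-free diaryliodonium O-arylation, which works on the phenoxide flanked by OAr and OMe where C-arylation is again blocked.

Step 11
Reactants: 20 5-(6-{4-[2,4-dimethoxy-6-(2,4,6-trimethoxyphenoxy)phenoxy]-2,6-dimethoxyphenoxy}-2,3,4-trimethoxyphenoxy)-1,2,3-trimethoxybenzene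
Product: 22 5-(6-{4-[2,4-dihydroxy-6-(2,4,6-trihydroxyphenoxy)phenoxy]-2,6-dihydroxyphenoxy}-2,3,4-trihydroxyphenoxy)benzene-1,2,3-triol (CNP0243665.0), via per-O-dibromoboryl ether 21 (not isolated)
Conditions: BBr3 (30 equiv), CH2Cl2, −78 °C → rt; then degassed H2O, Ar; Sephadex LH-20
Reagents that add atoms: none
Why: Exhaustive Lewis-acid O-demethylation, in which each ArOMe gives an aryloxyborane and MeBr while the diaryl ether bonds are inert, and hydrolysis releases the 13 phenols.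

**Compound list**
1 | 2,4,6-trimethoxyphenol | COc1cc(OC)c(O)c(OC)c1 | starting material
2 | 2-fluoro-4,6-dimethoxybenzaldehyde | COc1cc(F)c(C=O)c(OC)c1 | starting material
3 | 2,4-dimethoxy-6-(2,4,6-trimethoxyphenoxy)benzaldehyde | COc1cc(OC)c(Oc2cc(OC)cc(OC)c2C=O)c(OC)c1 | intermediate
4 | 2,4-dimethoxy-6-(2,4,6-trimethoxyphenoxy)phenyl formate | COc1cc(OC)c(Oc2cc(OC)cc(OC)c2OC=O)c(OC)c1 | intermediate
5 | 2,4-dimethoxy-6-(2,4,6-trimethoxyphenoxy)phenol | COc1cc(OC)c(Oc2cc(OC)cc(OC)c2O)c(OC)c1 | intermediate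
6 | 5-iodo-1,2,3-trimethoxybenzene | COc1cc(I)cc(OC)c1OC | starting material
7 | 1,3,5-trimethoxybenzene | COc1cc(OC)cc(OC)c1 | starting material
8 | 5-[hydroxy(tosyloxy)-λ3-iodanyl]-1,2,3-trimethoxybenzene | COc1cc(cc(OC)c1OC)I(O)OS(=O)(=O)c1ccc(C)cc1 | intermediate
9 | (3,4,5-trimethoxyphenyl)(2,4,6-trimethoxyphenyl)iodonium tosylate | COc1cc(cc(OC)c1OC)[I+]c1c(OC)cc(OC)cc1OC.Cc1ccc(cc1)S([O-])(=O)=O | intermediate
10 | 5-[2,4-dimethoxy-6-(2,4,6-trimethoxyphenoxy)phenoxy]-1,2,3-trimethoxybenzene | COc1cc(OC)c(Oc2cc(OC)cc(OC)c2Oc2cc(OC)c(OC)c(OC)c2)c(OC)c1 | intermediate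
11 | {4-[2,4-dimethoxy-6-(2,4,6-trimethoxyphenoxy)phenoxy]-2,6-dimethoxyphenoxy}trimethylsilane | COc1cc(OC)c(Oc2cc(OC)cc(OC)c2Oc2cc(OC)c(O[Si](C)(C)C)c(OC)c2)c(OC)c1 | intermediate
12 | 4-[2,4-dimethoxy-6-(2,4,6-trimethoxyphenoxy)phenoxy]-2,6-dimethoxyphenol | COc1cc(OC)c(Oc2cc(OC)cc(OC)c2Oc2cc(OC)c(O)c(OC)c2)c(OC)c1 | intermediate
13 | 2,3,4-trimethoxyphenol | COc1ccc(O)c(OC)c1OC | starting material
14 | 6-iodo-2,3,4-trimethoxyphenol | COc1cc(I)c(O)c(OC)c1OC | intermediate
15 | 6-iodo-2,3,4-trimethoxyphenyl pivalate | COc1cc(I)c(OC(=O)C(C)(C)C)c(OC)c1OC | intermediate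
16 | 6-[hydroxy(tosyloxy)-λ3-iodanyl]-2,3,4-trimethoxyphenyl pivalate | COc1cc(I(O)OS(=O)(=O)c2ccc(C)cc2)c(OC(=O)C(C)(C)C)c(OC)c1OC | intermediate
17 | [2-(pivaloyloxy)-3,4,5-trimethoxyphenyl](2,4,6-trimethoxyphenyl)iodonium tosylate | COc1cc([I+]c2c(OC)cc(OC)cc2OC)c(OC(=O)C(C)(C)C)c(OC)c1OC.Cc1ccc(cc1)S([O-])(=O)=O | intermediate
18 | 6-{4-[2,4-dimethoxy-6-(2,4,6-trimethoxyphenoxy)phenoxy]-2,6-dimethoxyphenoxy}-2,3,4-trimethoxyphenyl pivalate | COc1cc(OC)c(Oc2cc(OC)cc(OC)c2Oc2cc(OC)c(Oc3cc(OC)c(OC)c(OC)c3OC(=O)C(C)(C)C)c(OC)c2)c(OC)c1 | intermediate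
19 | 6-{4-[2,4-dimethoxy-6-(2,4,6-trimethoxyphenoxy)phenoxy]-2,6-dimethoxyphenoxy}-2,3,4-trimethoxyphenol | COc1cc(OC)c(Oc2cc(OC)cc(OC)c2Oc2cc(OC)c(Oc3cc(OC)c(OC)c(OC)c3O)c(OC)c2)c(OC)c1 | intermediate
20 | 5-(6-{4-[2,4-dimethoxy-6-(2,4,6-trimethoxyphenoxy)phenoxy]-2,6-dimethoxyphenoxy}-2,3,4-trimethoxyphenoxy)-1,2,3-trimethoxybenzene (tridecamethyl ether of the target) | COc1cc(OC)c(Oc2cc(OC)cc(OC)c2Oc2cc(OC)c(Oc3cc(OC)c(OC)c(OC)c3Oc3cc(OC)c(OC)c(OC)c3)c(OC)c2)c(OC)c1 | intermediate
21 | per-O-dibromoboryl ether of the target (each of the 13 OH written as OBBr2) | BrB(Br)Oc1cc(OB(Br)Br)c(Oc2cc(OB(Br)Br)cc(OB(Br)Br)c2Oc2cc(OB(Br)Br)c(Oc3cc(OB(Br)Br)c(OB(Br)Br)c(OB(Br)Br)c3Oc3cc(OB(Br)Br)c(OB(Br)Br)c(OB(Br)Br)c3)c(OB(Br)Br)c2)c(OB(Br)Br)c1 | intermediate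
22 | 5-(6-{4-[2,4-dihydroxy-6-(2,4,6-trihydroxyphenoxy)phenoxy]-2,6-dihydroxyphenoxy}-2,3,4-trihydroxyphenoxy)benzene-1,2,3-triol (CNP0243665.0, achiral) | Oc1cc(O)c(Oc2cc(O)cc(O)c2Oc2cc(O)c(Oc3cc(O)c(O)c(O)c3Oc3cc(O)c(O)c(O)c3)c(O)c2)c(O)c1 | target

**Step count and risks**
Total steps: 11. Longest linear sequence: 7 (steps 1, 2, 4, 5, 9, 10, 11); side branches are step 3 and steps 6–8.

The three steps most likely to fail:

Step 5 (one methyl out of eight). If TMSI also attacks methoxy groups next to the diaryl ether oxygens, the fallback sets out from 5 and brings ring C in with its phenol already masked. Commercial 2,6-dimethoxyphenol is iodinated (I2, NaHCO3) to 4-iodo-2,6-dimethoxyphenol F1 and acylated (PivCl, Et3N, DMAP) to 4-iodo-2,6-dimethoxyphenyl pivalate F2. Oxidation (mCPBA, TsOH·H2O) to the hydroxy(tosyloxy)iodoarene F3 and reaction with 7 gives [3,5-dimethoxy-4-(pivaloyloxy)phenyl](2,4,6-trimethoxyphenyl)iodonium tosylate F4. O-arylation of 5 with F4 (Cs2CO3, MeCN) gives the trimer pivalate F5, and methanol added to the same pot cleaves the ester, so the fallback comes back to the route at 12.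

Step 9 (tri-ortho-substituted ether from an electron-rich, ester-bearing aryl group). If aryl transfer or the pivalate fails, the fallback sets out from 12 and uses conventional polarity with a formyl group as the masked phenol. Commercial 5-bromo-1,2,3-trimethoxybenzene is formylated (Cl2CHOMe, TiCl4, Rieche) to 6-bromo-2,3,4-trimethoxybenzaldehyde F6. Copper-catalysed Ullmann coupling of 12 with F6 (CuI, picolinic acid, K3PO4, DMSO, 90 °C; the ortho-formyl group assists) gives the tetramer aldehyde 6-{4-[2,4-dimethoxy-6-(2,4,6-trimethoxyphenoxy)phenoxy]-2,6-dimethoxyphenoxy}-2,3,4-trimethoxybenzaldehyde F7. Dakin oxidation (H2O2, cat. H2SO4, MeOH) through the aryl formate F8 comes back to the route at 19.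

Step 11 (13-fold demethylation and isolation of an air-sensitive polyphenol). If BBr3 gives incomplete cleavage or the product cannot be purified as the free phenol, the fallback sets out from 20. It uses the push–pull system AlCl3/EtSH (CH2Cl2, 0 °C → rt) and does not purify the crude polyphenol; this is peracetylated in the same flask (Ac2O, pyridine) to the tridecaacetate F9. F9 is chromatographed on silica and released by acid-catalysed transesterification (cat. AcCl in degassed MeOH, Ar), coming back to the route at 22.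

**Further compounds**
F1 | step 5 | 4-iodo-2,6-dimethoxyphenol | COc1cc(I)cc(OC)c1O
F2 | step 5 | 4-iodo-2,6-dimethoxyphenyl pivalate | COc1cc(I)cc(OC)c1OC(=O)C(C)(C)C
F3 | step 5 | 4-[hydroxy(tosyloxy)-λ3-iodanyl]-2,6-dimethoxyphenyl pivalate | COc1cc(cc(OC)c1OC(=O)C(C)(C)C)I(O)OS(=O)(=O)c1ccc(C)cc1
F4 | step 5 | [3,5-dimethoxy-4-(pivaloyloxy)phenyl](2,4,6-trimethoxyphenyl)iodonium tosylate | COc1cc(cc(OC)c1OC(=O)C(C)(C)C)[I+]c1c(OC)cc(OC)cc1OC.Cc1ccc(cc1)S([O-])(=O)=O
F5 | step 5 | 4-[2,4-dimethoxy-6-(2,4,6-trimethoxyphenoxy)phenoxy]-2,6-dimethoxyphenyl pivalate | COc1cc(OC)c(Oc2cc(OC)cc(OC)c2Oc2cc(OC)c(OC(=O)C(C)(C)C)c(OC)c2)c(OC)c1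
F6 | step 9 | 6-bromo-2,3,4-trimethoxybenzaldehyde | COc1cc(Br)c(C=O)c(OC)c1OC
F7 | step 9 | 6-{4-[2,4-dimethoxy-6-(2,4,6-trimethoxyphenoxy)phenoxy]-2,6-dimethoxyphenoxy}-2,3,4-trimethoxybenzaldehyde | COc1cc(OC)c(Oc2cc(OC)cc(OC)c2Oc2cc(OC)c(Oc3cc(OC)c(OC)c(OC)c3C=O)c(OC)c2)c(OC)c1
F8 | step 9 | 6-{4-[2,4-dimethoxy-6-(2,4,6-trimethoxyphenoxy)phenoxy]-2,6-dimethoxyphenoxy}-2,3,4-trimethoxyphenyl formate | COc1cc(OC)c(Oc2cc(OC)cc(OC)c2Oc2cc(OC)c(Oc3cc(OC)c(OC)c(OC)c3OC=O)c(OC)c2)c(OC)c1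
F9 | step 11 | tridecaacetate of the target (each of the 13 OH as OAc) | CC(=O)Oc1cc(OC(C)=O)c(Oc2cc(OC(C)=O)cc(OC(C)=O)c2Oc2cc(OC(C)=O)c(Oc3cc(OC(C)=O)c(OC(C)=O)c(OC(C)=O)c3Oc3cc(OC(C)=O)c(OC(C)=O)c(OC(C)=O)c3)c(OC(C)=O)c2)c(OC(C)=O)c1
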